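## Analysis of the target

- The target is a 3,8''-linked biflavanone. Unit 1 is an eriodictyol skeleton (5,7-dihydroxychroman-4-one with a 3,4-dihydroxyphenyl group on C2). Unit 2 is a naringenin skeleton (5'',7''-dihydroxychroman-4-one with a 4-hydroxyphenyl group on C2''). The two are joined by one bond from C3 of unit 1 to C8'' of ring A''.
- There are three stereocentres. C2 and C3 are both R, which places the catechol ring and ring A'' cis on ring C of unit 1, so the two hydrogens are syn. C2'' is R and is too far from unit 1 for any relay of configuration.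
- C3–H is alpha to the C4 carbonyl and benzylic, so acid or base will epimerise the cis compound to the more stable trans isomer.
- Both C2–O1 bonds are beta-aryloxy ketones. They racemise by retro-oxa-Michael opening under base and are benzylic ethers open to hydrogenolysis. The seven phenols, one pair a catechol, are oxidation-prone.
- The hard bond is C3–C8''. It joins a carbon with two ring neighbours to an aromatic carbon flanked on both sides by oxygenated carbons, so making it by coupling of two finished halves is a tetra-ortho-type problem.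
- The strategy rests on the pattern of ring A''. C8'' lies between the oxygen-bearing carbons C7'' and C8a'', with the third oxygen on C5'' para to it, which is a 2-substituted phloroglucinol. Such a ring can be grown around the C3 substituent from a two-carbon alkynyl ether (C8'', C7'') and a four-carbon cyclobutenone (C8a'', C4a'', C5'', C6'').
- If both pyranone rings are kept as chromones until late, all three stereocentres come from two alkene hydrogenations, and syn addition gives the cis-2,3 relationship.

## Retrosynthetic reasoning

**27 from 26.** The seven O–benzyl bonds are cut last. Hydrogenolysis is neutral, which the epimerisable C3 and the two beta-aryloxy ketones require, and one protecting group throughout gives a single final operation.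

**26 from 25 from 24.** The C–H bonds at C2, C3 and C2'' are disconnected, leading back to the achiral biflavone 24. Syn delivery of hydrogen across C2=C3 gives the cis-2,3 relationship directly. C2 and C2'' have the same spatial sense when the two chromones are drawn alike, so one antipode of one catalyst can serve both rings. The catalyst type that hydrogenates flavones also reduces the carbonyls, so the route passes through the bis-carbinol 25 and a buffered oxidation returns the ketones in 26.

**24 from 22, 20, 17 and 16.** Ring C'' is opened at O1''–C2'' and at C4''–C4a''. O1'' is the free phenol of 16, C4'' is a formyl carbon placed ortho to it, and C2''/C3'' come from arylacetylene 18. A Fries or Friedel–Crafts cinnamoylation was not used because the Lewis acids would strip benzyl ethers, in particular the one peri to the C4 carbonyl. A magnesium phenoxide delivers a one-carbon electrophile only ortho, and the single free ortho position of 16 is C4a''. Addition of 19 to aldehyde 17, oxidation to ynone 21 and 6-endo closure give the chromone directly, so no separate dehydrogenation is needed. The silyl group on O7'' is exchanged for benzyl at 22, after O1'' is locked in the ring and before any stereocentre exists.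

**16 from 10 and 13 (key disconnection).** Ring A'' is cut at C8a''–C8'' and at C7''–C6''. This removes the whole arene and leaves C3 attached to a linear alkyne, so the hindered junction is made as an sp2–sp bond before the arene exists. The forward reaction must place the C3-bearing carbon between a hydroxyl and an oxygenated carbon, which the polarity of the ketene–ynol ether addition does. A benzyl group on the alkynyl oxygen would give uniform protection, but benzyl alkynyl ethers rearrange by a [3,3] shift below the temperature at which a cyclobutenone opens, and simple alkyl alkynyl ethers fragment by a retro-ene path. A triisopropylsilyl ynol ether has neither escape. It also leaves the three oxygens of ring A'' differentiated in 16: free at C8a'', silylated at C7'', benzylated at C5''.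

**10 from 7, 6, and 4 plus 5.** The O–C(sp) bond is cut back to terminal alkyne 7, whose acetylide is oxidised to ynolate 9 and silylated on oxygen. The C3–C(sp) bond is cut back to enol triflate 4 and silylacetylene 5 (Sonogashira coupling, then desilylation of 6). This takes three steps where one coupling of a preformed alkoxyethynyl metal would do, in exchange for an ynol ether that survives the key step.

**4 from 3 from 1.** The triflate needs a flavonol in which O3 alone is free. Direct benzylation of the aglycone of 1 leaves O5, not O3, unprotected. In 1 the sugar masks O3, so exhaustive benzylation to 2 and acid hydrolysis give 3.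

**13 from 11 and 12.** The benzyl group that ends on O5'' is put on the cyclobutenone by vinylogous transesterification of the commercial ethyl compound 11 with 12.

## Alternatives that were turned down

**Alternative 1:** Disconnection of C2''–C3'' of unit 2.
- Forward step: diazoketone A2 loses N2 with Rh2(S-PTTL)4, and the carbenoid inserts into a benzylic C–H bond of the 4-benzyloxybenzyl ether on O1'', closing ring C'' and giving A1.
- For it: C2'' is set by the catalyst in the ring-forming event, at the flavanone oxidation level, with no late reduction of ring C''. On that point it is stronger than the chosen route.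
- Against it: A2 already contains unit 1 with its cis stereocentres and the C3–C8'' bond, so the two hardest features of the target are assumed, not made. The diazoketone must be built next to an epimerisable C3–H. The ether oxygen competes for the carbenoid, and the resulting oxonium ylide shifts a benzyl group to give a five-membered benzofuranone. Six-membered insertions are the less favoured mode.
- Comparison: the chosen strategy gives up catalyst-controlled ring closure at C2'' but makes the C3–C8'' junction, which Alternative 1 leaves open.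

**Alternative 2:** Disconnection of O1–C2 and C3–C4 of unit 1.
- Forward step: the ortho-quinone methide released from benzyl alcohol A5 by a chiral binaphthyl phosphoric acid adds across Z-stilbene A4 to give flavan A3.
- For it: the cis-2,3 relationship comes from the alkene geometry by suprafacial addition, with no hydrogenation of a tetrasubstituted alkene. On that point it is stronger than the chosen route, and it is convergent.
- Against it: both ends of the stilbene carry electron-rich aryl groups, so the orientation of addition is poorly biased. The acid that generates the quinone methide can isomerise the Z-alkene, or the addition can go stepwise through a benzylic cation, and either loses the cis relationship. The aryl group on the alkene is di-ortho-substituted. C4 arrives as a methylene and must be oxidised to the ketone in the presence of seven benzyl ether methylenes and the benzylic C2–H.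
- Comparison: the chosen strategy carries C4 at the ketone level throughout and has no regiochemical ambiguity in the ring-forming step.

**Alternative 3:** Disconnection of O1''–C2'' and C3''–C4'' of unit 2.
- Forward step: the quinone methide generated on ring A'' from benzyl alcohol A7 adds styrene A8 under a chiral binaphthyl phosphoric acid to give A6.
- For it: a styrene is a well-behaved partner with clear orientation, and C2'' is set in the cycloaddition. This is at least as strong as the chosen route for C2''.
- Against it: A7 contains unit 1 complete, so again the C3–C8'' bond and the cis centres are presupposed. The acid can epimerise C3. The catalyst must override the existing stereocentres. C4'' must then be oxidised from methylene to ketone next to many benzylic positions.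
- Comparison: the chosen route adds steps for ring C'', but these steps are simple and also leave C4'' as a carbonyl.

Key step: step 7

**Assumptions**
- 1-(Benzyloxy)-4-ethynylbenzene 18 is taken as a catalogue compound.
- In step 12 the antipode of the carbene ligand that gives 2R flavans is used; which antipode that is should be fixed on a simple flavone first.
- Compounds 16 to 26 are hindered about the C3–C8'' bond and may show slowly interconverting rotamers; this does not affect the stereocentres of 27.

## Route

**Step 1**
Reactants: 1 rutin (quercetin 3-O-rutinoside)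
Product: 3 5,7,3',4'-tetra-O-benzylquercetin, via tetra-O-benzylrutin 2 (not isolated)
Conditions: BnBr (8 equiv), K2CO3, DMF, 80 °C; then 2 M HCl, EtOH, 80 °C
Reagents that add atoms: benzyl bromide, BrCc1ccccc1
Why: Williamson etherification of the four phenols (the chelated 5-OH needs the excess and heat; any benzylation of sugar hydroxyls is lost with the sugar), then acid hydrolysis of the enol glycoside should free O3 alone.

**Step 2**
Reactants: 3 5,7,3',4'-tetra-O-benzylquercetin
Product: 4 tetra-O-benzylquercetin 3-O-triflate
Conditions: Tf2O, pyridine, CH2Cl2, 0 °C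
Reagents that add atoms: trifluoromethanesulfonic anhydride, O=S(=O)(OS(=O)(=O)C(F)(F)F)C(F)(F)F
Why: O-sulfonylation of the only free hydroxyl, an acidic enol, should give the enol triflate.

**Step 3**
Reactants: 4 tetra-O-benzylquercetin 3-O-triflate; 5 (trimethylsilyl)acetylene
Product: 6 tetra-O-benzyl 3-[(trimethylsilyl)ethynyl]luteolin
Conditions: PdCl2(PPh3)2 (5 mol%), CuI (10 mol%), Et3N, DMF, 60 °C
Reagents that add atoms: none
Why: Sonogashira coupling; the enol triflate alpha to the chromone carbonyl should undergo oxidative addition readily, and the linear alkyne is not affected by the crowding at C3.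

**Step 4**
Reactants: 6 tetra-O-benzyl 3-[(trimethylsilyl)ethynyl]luteolin
Product: 7 tetra-O-benzyl 3-ethynylluteolin
Conditions: K2CO3 (0.2 equiv), MeOH/THF, 0 °C to rt
Reagents that add atoms: none
Why: Methanolysis of the C(sp)–Si bond; the fully substituted chromone should tolerate brief catalytic carbonate.

**Step 5**
Reactants: 7 tetra-O-benzyl 3-ethynylluteolin
Product: 10 tetra-O-benzyl 3-[(triisopropylsilyloxy)ethynyl]luteolin, via lithium acetylide 8 (not isolated), via lithium ynolate 9 (not isolated)
Conditions: LiN(SiMe3)2, THF, −78 °C; t-BuOOLi (from t-BuOOH and LiN(SiMe3)2), −78 to 0 °C; then TIPSOTf, −78 °C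
Reagents that add atoms: tert-butyl hydroperoxide, CC(C)(C)OO; triisopropylsilyl trifluoromethanesulfonate, CC(C)[Si](C(C)C)(C(C)C)OS(=O)(=O)C(F)(F)F
Why: Oxidation of a lithium acetylide by lithium tert-butyl peroxide gives the ynolate, and the bulky silyl triflate silylates it on oxygen (siloxyalkyne synthesis by acetylide oxidation); the amide base is non-nucleophilic and should spare the chromone.

**Step 6**
Reactants: 11 3-ethoxycyclobut-2-en-1-one; 12 benzyl alcohol
Product: 13 3-(benzyloxy)cyclobut-2-en-1-one
Conditions: BnOH (3 equiv), PPTS (5 mol%), toluene, 35 °C, reduced pressure (EtOH removed)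
Reagents that add atoms: none
Why: Acid-catalysed transetherification of a vinylogous ester through the mixed ketal, driven by removal of the more volatile ethanol.

**Step 7**
Reactants: 10 tetra-O-benzyl 3-[(triisopropylsilyloxy)ethynyl]luteolin; 13 3-(benzyloxy)cyclobut-2-en-1-one
Product: 16 5,7-bis(benzyloxy)-2-[3,4-bis(benzyloxy)phenyl]-3-[4-(benzyloxy)-2-hydroxy-6-(triisopropylsilyloxy)phenyl]chromen-4-one, via vinylketene 14 (not isolated), via vinylcyclobutenone 15 (not isolated)
Conditions: 13 (1.5 equiv, added over 2 h), toluene, 85 °C, then 110 °C, sealed tube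
Reagents that add atoms: none
Why: Heating 13 triggers a conrotatory 4π ring opening to vinylketene 14, whose ketene carbon is attacked by the nucleophilic alkyne carbon of 10 (the one bonded to C3, beta to the silyloxy group) while the oxygen-bearing alkyne carbon bonds to the ketene alpha-carbon, a regioselective [2+2] addition that gives 15. A second 4π opening of 15 produces a dienylketene that closes ring A'' by 6π electrocyclisation between the ketene carbon and the terminal methylene and tautomerises to phenol 16, the two new skeletal bonds being C8a''–C8'' and C7''–C6''. The closest known reaction is the Danheiser benzannulation of cyclobutenones with siloxyalkynes to resorcinol monosilyl ethers; a 3-alkoxycyclobutenone and a chromon-3-yl alkyne are new members of the two substrate families. No stereocentre is formed. The selectivity that matters is regiochemical and is fixed by the polarity of the ketene–ynol ether pair: the C3-bearing carbon ends between the new hydroxyl and the silyloxy carbon, with the benzyloxy carbon para to it, which is the 2-substituted phloroglucinol pattern of ring A''. Chemoselectivity rests on the silyl ynol ether, which cannot fragment by retro-ene or [3,3] pathways at these temperatures, and on slow addition of 13, which keeps the ketene concentration low so that the hindered phenol of 16 is not acylated. The hindered C3–C8'' bond is already present in 10 as an unencumbered sp2–sp bond, so no coupling at a di-ortho-substituted arene is needed. The three ring oxygens emerge differentiated: free at C8a'', silylated at C7'', benzylated at C5''.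

**Step 8**
Reactants: 16 the phenol from step 7
Product: 17 5,7-bis(benzyloxy)-2-[3,4-bis(benzyloxy)phenyl]-3-[4-(benzyloxy)-3-formyl-2-hydroxy-6-(triisopropylsilyloxy)phenyl]chromen-4-one
Conditions: MgCl2, Et3N, (CH2O)n, MeCN/THF, 75 °C
Reagents that add atoms: paraformaldehyde (as formaldehyde), C=O
Why: Magnesium-mediated ortho-formylation (Casnati–Skattebøl): the magnesium phenoxide delivers formaldehyde only ortho and a second formaldehyde oxidises the benzylic alkoxide; the one free ortho position is C4a'', and C6'' is shielded by the silyl ether.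

**Step 9**
Reactants: 17 the salicylaldehyde from step 8; 18 1-(benzyloxy)-4-ethynylbenzene
Product: 20 propargylic alcohol, 3-{4-(benzyloxy)-2-hydroxy-3-[1-hydroxy-3-(4-benzyloxyphenyl)prop-2-yn-1-yl]-6-(triisopropylsilyloxy)phenyl} tetra-O-benzyl flavone (carbinol centre uncontrolled), via alkynylmagnesium bromide 19 (not isolated)
Conditions: 18 (3 equiv), EtMgBr, THF, 0 °C to rt; then 17, −20 to 0 °C; aq. NH4Cl
Reagents that add atoms: none
Why: 1,2-Addition of an alkynyl Grignard reagent to the chelated magnesium salicylaldehyde (one equivalent is spent on the phenol); the hindered vinylogous-ester carbonyl of the flavone should not compete with an aldehyde at this temperature, and the new carbinol centre is removed in step 10.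

**Step 10**
Reactants: 20 the propargylic alcohol from step 9
Product: 22 5,7,3',4',5'',4'''-hexa-O-benzyl-7''-O-triisopropylsilyl-3,8''-biflavone, via ynone 21 (not isolated)
Conditions: MnO2, CH2Cl2, rt; filter; then Et2NH, EtOH/THF, 50 °C
Reagents that add atoms: none
Why: MnO2 oxidises the doubly activated (benzylic and propargylic) alcohol; the secondary amine adds to the ynone and the phenol displaces it from the beta-amino enone, a 6-endo closure that should give the chromone, not the aurone.

**Step 11**
Reactants: 22 the silyl biflavone from step 10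
Product: 24 5,7,3',4',5'',7'',4'''-hepta-O-benzyl-3,8''-biflavone, via caesium phenoxide 23 (not isolated)
Conditions: CsF, BnBr, DMF, rt
Reagents that add atoms: benzyl bromide, BrCc1ccccc1
Why: Fluoride cleaves the aryl silyl ether and the phenoxide is benzylated in the same flask; there is no stereocentre yet, and any silyl group lost in step 10 is benzylated here as well.

**Step 12**
Reactants: 24 hepta-O-benzyl-3,8''-biflavone
Product: 25 hepta-O-benzyl bis-chroman-4-ol with the configuration of 27 at C2, C3 and C2'' (C4 and C4'' uncontrolled)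
Conditions: H2 (120 bar), Ru(cod)(2-methylallyl)2 (5 mol%), SINpEt·HBF4 (10 mol%), KOt-Bu (15 mol%), toluene, 40 °C
Reagents that add atoms: none
Why: Proposed new method: a chiral Ru–carbene hydride (SINpEt = 1,3-bis[1-(1-naphthyl)ethyl]-4,5-dihydroimidazol-2-ylidene) is expected to bind each pyranone C=C on one face and deliver both hydrogens syn, so that one catalyst antipode sets C2'' at the trisubstituted alkene of ring C'' and C2/C3 (cis by syn addition) at the tetrasubstituted alkene of unit 1, since both chromones present the same O1–C2(aryl) motif; the C4 and C4'' carbonyls are expected to be reduced as well and are restored in step 13; the closest known reaction is the Ru–N-heterocyclic carbene catalysed asymmetric hydrogenation of flavones and 2-alkylchromones to flavanols, which has not been shown for a 2,3-diaryl (tetrasubstituted) chromone.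

**Step 13**
Reactants: 25 the bis-chromanol from step 12
Product: 26 (2R,3R,2''R)-hepta-O-benzyl biflavanone
Conditions: Dess–Martin periodinane, NaHCO3, CH2Cl2, 0 °C to rt
Reagents that add atoms: none
Why: Buffered, non-basic oxidation of the two benzylic carbinols returns the ketones without enolising C3; material that kept a carbonyl in step 12 converges on the same product.

**Step 14**
Reactants: 26 (2R,3R,2''R)-hepta-O-benzyl biflavanone
Product: 27 the target, (2R,3R,2''R)-3,8''-biflavanone CNP0105436.4
Conditions: H2 (1 atm), Pd(OH)2/C, EtOAc/MeOH, rt, short reaction time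
Reagents that add atoms: none
Why: Neutral hydrogenolysis of seven aryl benzyl ethers; no acid or base is present, so C3 should stay cis and C2/C2'' should not open.

## Compound list

1 | rutin | C[C@H]1[C@@H]([C@H]([C@H]([C@@H](O1)OC[C@@H]2[C@H]([C@@H]([C@H]([C@@H](O2)Oc3c(-c4ccc(O)c(O)c4)oc4cc(O)cc(O)c4c3=O)O)O)O)O)O)O | starting material
2 | 5,7,3',4'-tetra-O-benzylrutin | C[C@H]1[C@@H]([C@H]([C@H]([C@@H](O1)OC[C@@H]2[C@H]([C@@H]([C@H]([C@@H](O2)Oc3c(-c4ccc(OCc5ccccc5)c(OCc5ccccc5)c4)oc4cc(OCc5ccccc5)cc(OCc5ccccc5)c4c3=O)O)O)O)O)O)O | intermediate (not isolated)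
3 | 5,7,3',4'-tetra-O-benzylquercetin | O=c1c(O)c(-c2ccc(OCc3ccccc3)c(OCc3ccccc3)c2)oc2cc(OCc3ccccc3)cc(OCc3ccccc3)c12 | intermediate
4 | tetra-O-benzylquercetin 3-O-triflate | O=c1c(OS(=O)(=O)C(F)(F)F)c(-c2ccc(OCc3ccccc3)c(OCc3ccccc3)c2)oc2cc(OCc3ccccc3)cc(OCc3ccccc3)c12 | intermediate
5 | (trimethylsilyl)acetylene | C#C[Si](C)(C)C | starting material
6 | tetra-O-benzyl 3-[(trimethylsilyl)ethynyl]luteolin | O=c1c(C#C[Si](C)(C)C)c(-c2ccc(OCc3ccccc3)c(OCc3ccccc3)c2)oc2cc(OCc3ccccc3)cc(OCc3ccccc3)c12 | intermediate
7 | tetra-O-benzyl 3-ethynylluteolin | O=c1c(C#C)c(-c2ccc(OCc3ccccc3)c(OCc3ccccc3)c2)oc2cc(OCc3ccccc3)cc(OCc3ccccc3)c12 | intermediate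
8 | lithium acetylide of 7 | O=c1c(C#C[Li])c(-c2ccc(OCc3ccccc3)c(OCc3ccccc3)c2)oc2cc(OCc3ccccc3)cc(OCc3ccccc3)c12 | intermediate (not isolated)
9 | lithium ynolate | O=c1c(C#C[O-])c(-c2ccc(OCc3ccccc3)c(OCc3ccccc3)c2)oc2cc(OCc3ccccc3)cc(OCc3ccccc3)c12.[Li+] | intermediate (not isolated)
10 | tetra-O-benzyl 3-[(triisopropylsilyloxy)ethynyl]luteolin | O=c1c(C#CO[Si](C(C)C)(C(C)C)C(C)C)c(-c2ccc(OCc3ccccc3)c(OCc3ccccc3)c2)oc2cc(OCc3ccccc3)cc(OCc3ccccc3)c12 | intermediate
11 | 3-ethoxycyclobut-2-en-1-one | CCOC1=CC(=O)C1 | starting material
12 | benzyl alcohol | OCc1ccccc1 | starting material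
13 | 3-(benzyloxy)cyclobut-2-en-1-one | O=C1C=C(OCc2ccccc2)C1 | intermediate
14 | 3-(benzyloxy)buta-1,3-dien-1-one (vinylketene) | O=C=CC(=C)OCc1ccccc1 | intermediate (not isolated)
15 | 4-[1-(benzyloxy)ethenyl]-2-(tetra-O-benzylflavon-3-yl)-3-(triisopropylsilyloxy)cyclobut-2-en-1-one (racemic at the ring CH) | O=c1c(C4=C(O[Si](C(C)C)(C(C)C)C(C)C)C(C(=C)OCc5ccccc5)C4=O)c(-c2ccc(OCc3ccccc3)c(OCc3ccccc3)c2)oc2cc(OCc3ccccc3)cc(OCc3ccccc3)c12 | intermediate (not isolated)
16 | 5,7-bis(benzyloxy)-2-[3,4-bis(benzyloxy)phenyl]-3-[4-(benzyloxy)-2-hydroxy-6-(triisopropylsilyloxy)phenyl]chromen-4-one | O=c1c(-c4c(O)cc(OCc5ccccc5)cc4O[Si](C(C)C)(C(C)C)C(C)C)c(-c2ccc(OCc3ccccc3)c(OCc3ccccc3)c2)oc2cc(OCc3ccccc3)cc(OCc3ccccc3)c12 | intermediate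
17 | 3-[4-(benzyloxy)-3-formyl-2-hydroxy-6-(triisopropylsilyloxy)phenyl] tetra-O-benzyl flavone | O=c1c(-c4c(O)c(C=O)c(OCc5ccccc5)cc4O[Si](C(C)C)(C(C)C)C(C)C)c(-c2ccc(OCc3ccccc3)c(OCc3ccccc3)c2)oc2cc(OCc3ccccc3)cc(OCc3ccccc3)c12 | intermediate
18 | 1-(benzyloxy)-4-ethynylbenzene | C#Cc1ccc(OCc2ccccc2)cc1 | starting material
19 | [(4-benzyloxyphenyl)ethynyl]magnesium bromide | Br[Mg]C#Cc1ccc(OCc2ccccc2)cc1 | intermediate (not isolated)
20 | propargylic alcohol (carbinol centre uncontrolled) | O=c1c(-c4c(O)c(C(O)C#Cc6ccc(OCc7ccccc7)cc6)c(OCc5ccccc5)cc4O[Si](C(C)C)(C(C)C)C(C)C)c(-c2ccc(OCc3ccccc3)c(OCc3ccccc3)c2)oc2cc(OCc3ccccc3)cc(OCc3ccccc3)c12 | intermediate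
21 | ortho-hydroxyaryl ynone | O=c1c(-c4c(O)c(C(=O)C#Cc6ccc(OCc7ccccc7)cc6)c(OCc5ccccc5)cc4O[Si](C(C)C)(C(C)C)C(C)C)c(-c2ccc(OCc3ccccc3)c(OCc3ccccc3)c2)oc2cc(OCc3ccccc3)cc(OCc3ccccc3)c12 | intermediate (not isolated)
22 | hexa-O-benzyl-7''-O-triisopropylsilyl-3,8''-biflavone | O=c1c(-c4c5oc(-c6ccc(OCc7ccccc7)cc6)cc(=O)c5c(OCc6ccccc6)cc4O[Si](C(C)C)(C(C)C)C(C)C)c(-c2ccc(OCc3ccccc3)c(OCc3ccccc3)c2)oc2cc(OCc3ccccc3)cc(OCc3ccccc3)c12 | intermediate
23 | caesium 7''-phenoxide of the biflavone | O=c1c(-c4c5oc(-c6ccc(OCc7ccccc7)cc6)cc(=O)c5c(OCc6ccccc6)cc4[O-])c(-c2ccc(OCc3ccccc3)c(OCc3ccccc3)c2)oc2cc(OCc3ccccc3)cc(OCc3ccccc3)c12.[Cs+] | intermediate (not isolated)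
24 | hepta-O-benzyl-3,8''-biflavone | O=c1c(-c4c5oc(-c6ccc(OCc7ccccc7)cc6)cc(=O)c5c(OCc6ccccc6)cc4OCc8ccccc8)c(-c2ccc(OCc3ccccc3)c(OCc3ccccc3)c2)oc2cc(OCc3ccccc3)cc(OCc3ccccc3)c12 | intermediate
25 | hepta-O-benzyl bis-chroman-4-ol, geometry of 27 at C2, C3 and C2'' (formally 2R,3S,2''R because the carbinol changes the priorities at C3); C4 and C4'' mixed | OC1C[C@H](c2ccc(OCc3ccccc3)cc2)Oc2c1c(OCc3ccccc3)cc(OCc3ccccc3)c2[C@H]1C(O)c2c(OCc3ccccc3)cc(OCc3ccccc3)cc2O[C@H]1c1ccc(OCc2ccccc2)c(OCc2ccccc2)c1 | intermediate
26 | (2R,3R,2''R)-hepta-O-benzyl biflavanone | O=C1C[C@H](c2ccc(OCc3ccccc3)cc2)Oc2c1c(OCc3ccccc3)cc(OCc3ccccc3)c2[C@H]1C(=O)c2c(OCc3ccccc3)cc(OCc3ccccc3)cc2O[C@H]1c1ccc(OCc2ccccc2)c(OCc2ccccc2)c1 | intermediate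
27 | CNP0105436.4, (2R,3R,2''R)-3,8''-biflavanone | O=C1C[C@H](c2ccc(O)cc2)Oc2c1c(O)cc(O)c2[C@H]1C(=O)c2c(O)cc(O)cc2O[C@H]1c1ccc(O)c(O)c1 | target

## Step count and risk

Total: 14 steps. Longest linear sequence: 13 steps (steps 1–5 and 7–14, from 1); step 6 is a one-step branch.

**Step 12 (labelled step).**
- What may go wrong: the catalyst may fail to turn over at the tetrasubstituted C2=C3, whose 3-aryl group stands perpendicular and blocks both faces. Facial selectivity at unit 1 may also be eroded, because rotamers about C3–C8'' present different environments. Ring C'' alone should behave as a normal flavone.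
- Fallback, from 24 to 27, by known reactions:
  - A copper hydride conjugate reduction (Cu(OAc)2, a DTBM-SEGPHOS-type bisphosphine of the hand that gives 2R, (EtO)2MeSiH, t-BuOH, toluene), a known asymmetric 1,4-reduction of 2-substituted chromones, should reduce only the unhindered ring C'' alkene and give the (2''R)-flavanone–flavone F1.
  - Hydrogenation of F1 over Pd(OH)2/C in EtOAc/MeOH under pressure then adds hydrogen cis across C2=C3 without facial control and removes the benzyl groups in the same operation.
  - This gives 27 together with its (2S,3S,2''R) diastereomer F2, which are separated by preparative reversed-phase HPLC. The route is rejoined at 27 at the cost of half the material; steps 12–14 are replaced.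

**Step 7 (key step).**
- What may go wrong: ring opening of the alkoxy-stabilised cyclobutenone may need temperatures at which it oligomerises. The chromonyl group may lower the nucleophilicity of the alkyne so that ketene dimerisation wins. A second vinylketene may acylate the product phenol.
- Fallback, from 4 to 24, by coupling a preformed ring A''–C'' unit:
  - 4',5,7-Tri-O-benzylapigenin F3 (from apigenin, BnBr, K2CO3, DMF) is iodinated at C8 (I2, CF3CO2Ag, CH2Cl2) to the 8-iodoflavone F4.
  - F4 is borylated (B2pin2, PdCl2(dppf), KOAc, dioxane) to the pinacol boronate F5.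
  - F5 is joined to triflate 4 by Suzuki–Miyaura coupling (Pd(OAc)2, SPhos, K3PO4, toluene/water, 90 °C) to give 24 directly; steps 3–11 are then not needed.
  - The price is a tetra-ortho-substituted coupling with protodeboronation as competitor, which is the problem the benzannulation was chosen to avoid.

**Step 5.**
- What may go wrong: the acetylide or the peroxide may attack the chromone (addition at C2 with ring opening, or nucleophilic epoxidation), and the siloxyalkyne may hydrolyse on work-up.
- Fallback, from 7 to 10, by electrophilic oxygenation of the alkyne: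
  - PhI(OH)OTs in CHCl3 converts 7 into the alkynyl(phenyl)iodonium tosylate F6.
  - Catalytic CuOTf in MeCN rearranges F6 to the alkynyl tosylate F7.
  - MeLi at −78 °C attacks sulfur and releases ynolate 9, which is silylated with TIPSOTf as before to give 10.

**Step 6.**
- What may go wrong: the alcohol may attack the strained carbonyl and open the ring to an acetoacetate-type ester, or the enone may polymerise under acid.
- Fallback, from 11 to 13: hydrolysis (aq. HCl, 0 °C) gives cyclobutane-1,3-dione F8, a strongly acidic enol, which is O-benzylated with 12 under Mitsunobu conditions (PPh3, DIAD, THF, 0 °C).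

**Step 14.**
- What may go wrong: hydrogenolysis of the benzylic C2–O1 and C2''–O1'' bonds (ring opening to dihydrochalcones), over-reduction of the ketones, and epimerisation at C3 on prolonged contact with the catalyst.
- Fallback, from 26 to 27: non-reductive debenzylation with BCl3 and pentamethylbenzene as cation scavenger in CH2Cl2 at −78 °C; no new compound is made.

## Further compounds

F1 | step 12 | (2''R)-hepta-O-benzyl flavanone–flavone (ring C'' reduced, unit 1 still a chromone) | O=C1C[C@H](c2ccc(OCc3ccccc3)cc2)Oc2c1c(OCc3ccccc3)cc(OCc3ccccc3)c2-c1c(-c2ccc(OCc3ccccc3)c(OCc3ccccc3)c2)oc2cc(OCc3ccccc3)cc(OCc3ccccc3)c2c1=O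
F2 | step 12 | (2S,3S,2''R) diastereomer of the target | O=C1C[C@H](c2ccc(O)cc2)Oc2c1c(O)cc(O)c2[C@@H]1C(=O)c2c(O)cc(O)cc2O[C@@H]1c1ccc(O)c(O)c1
F3 | step 7 | 4',5,7-tri-O-benzylapigenin | O=c1cc(-c2ccc(OCc3ccccc3)cc2)oc2cc(OCc3ccccc3)cc(OCc3ccccc3)c12
F4 | step 7 | 8-iodo-4',5,7-tri-O-benzylapigenin | O=c1cc(-c2ccc(OCc3ccccc3)cc2)oc2c(I)c(OCc3ccccc3)cc(OCc3ccccc3)c12
F5 | step 7 | 4',5,7-tri-O-benzylapigenin-8-boronic acid pinacol ester | O=c1cc(-c2ccc(OCc3ccccc3)cc2)oc2c(B3OC(C)(C)C(C)(C)O3)c(OCc3ccccc3)cc(OCc3ccccc3)c12
F6 | step 5 | [(tetra-O-benzylflavon-3-yl)ethynyl](phenyl)iodonium tosylate | O=c1c(C#C[I+]c4ccccc4)c(-c2ccc(OCc3ccccc3)c(OCc3ccccc3)c2)oc2cc(OCc3ccccc3)cc(OCc3ccccc3)c12.Cc1ccc(cc1)S(=O)(=O)[O-]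
F7 | step 5 | (tetra-O-benzylflavon-3-yl)ethynyl tosylate | O=c1c(C#COS(=O)(=O)c4ccc(C)cc4)c(-c2ccc(OCc3ccccc3)c(OCc3ccccc3)c2)oc2cc(OCc3ccccc3)cc(OCc3ccccc3)c12
F8 | step 6 | cyclobutane-1,3-dione | O=C1CC(=O)C1
F0 | step 14 | none | none
A1 | alternative 1 | hexa-O-benzyl 5''-O-triisopropylsilyl (2R,3R,2''R) target | O=C1C[C@H](c2ccc(OCc3ccccc3)cc2)Oc2c1c(O[Si](C(C)C)(C(C)C)C(C)C)cc(OCc3ccccc3)c2[C@H]1C(=O)c2c(OCc3ccccc3)cc(OCc3ccccc3)cc2O[C@H]1c1ccc(OCc3ccccc3)c(OCc3ccccc3)c1
A2 | alternative 1 | diazoketone on C4a'' with a 4-benzyloxybenzyl ether on O1'' | [N-]=[N+]=CC(=O)c1c(O[Si](C(C)C)(C(C)C)C(C)C)cc(OCc2ccccc2)c([C@H]2C(=O)c3c(OCc4ccccc4)cc(OCc4ccccc4)cc3O[C@H]2c2ccc(OCc3ccccc3)c(OCc3ccccc3)c2)c1OCc1ccc(OCc2ccccc2)cc1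
A3 | alternative 2 | hepta-O-benzyl cis-2,3-diaryl flavan with C4 as methylene | O=C1C[C@H](c2ccc(OCc3ccccc3)cc2)Oc2c1c(OCc3ccccc3)cc(OCc3ccccc3)c2[C@H]1Cc2c(OCc3ccccc3)cc(OCc3ccccc3)cc2O[C@H]1c1ccc(OCc3ccccc3)c(OCc3ccccc3)c1
A4 | alternative 2 | Z-stilbene joining ring B to C8'' of the (2''R)-tri-O-benzyl flavanone | O=C1C[C@H](c2ccc(OCc3ccccc3)cc2)Oc2c1c(OCc3ccccc3)cc(OCc3ccccc3)c2/C=C\c1ccc(OCc2ccccc2)c(OCc2ccccc2)c1
A5 | alternative 2 | 3,5-bis(benzyloxy)-2-(hydroxymethyl)phenol | OCc1c(O)cc(OCc2ccccc2)cc1OCc1ccccc1
A6 | alternative 3 | hepta-O-benzyl target with C4'' as methylene | C1C[C@H](c2ccc(OCc3ccccc3)cc2)Oc2c1c(OCc3ccccc3)cc(OCc3ccccc3)c2[C@H]1C(=O)c2c(OCc3ccccc3)cc(OCc3ccccc3)cc2O[C@H]1c1ccc(OCc3ccccc3)c(OCc3ccccc3)c1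
A7 | alternative 3 | ring A'' 2-hydroxybenzyl alcohol carrying (2R,3R) unit 1 on C8'' | OCc1c(OCc2ccccc2)cc(OCc2ccccc2)c([C@H]2C(=O)c3c(OCc4ccccc4)cc(OCc4ccccc4)cc3O[C@H]2c2ccc(OCc3ccccc3)c(OCc3ccccc3)c2)c1O
A8 | alternative 3 | 4-(benzyloxy)styrene | C=Cc1ccc(OCc2ccccc2)cc1
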